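## Structural features

Prinsepiol (12) is a C2-symmetric 3,7-dioxabicyclo[3.3.0]octane in which two oxolane rings (ring 1: C1–C2–O3–C4–C5; ring 2: C5–C6–O7–C8–C1) are fused cis along the C1–C5 bond. C2 and C6 each carry a 4-hydroxy-3-methoxyphenyl group, C4 and C8 are methylenes, and both bridgeheads are tertiary alcohols. The four stereocentres are contiguous (C2–C1–C5–C6; 1S,2R,5S,6R): the two hydroxyls are cis because the ring fusion allows nothing else, and each aryl group is cis to the hydroxyl on the neighbouring carbon, that is, on the convex face. The fragile parts are the benzylic ether bonds C2–O3 and C6–O7, which lie para to a phenolic oxygen and therefore ionise under acid, open through a phenoxide (quinone methide) and cleave on hydrogenolysis; the free phenols are also easily oxidised. The real difficulty is the vicinal pair of fully substituted, oxygen-bearing carbons C1/C5, held in a fixed relation to C2 and C6 and in one enantiomeric series. The carbon skeleton consists of two C6–C3 units joined through their side-chain β-carbons (C1–C5), and each ring oxygen ties the benzylic carbon of one unit to the terminal carbon of the other. The key step uses exactly this: β–β coupling of two ferulic acid radicals makes C1–C5, the carboxyl groups close ring 1 and ring 2 at C2–O3 and C6–O7, and C1 and C5 are left as C–H acids next to lactone carbonyls, where hydroxyl can be introduced later with the ring fusion dictating the configuration.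

## Logic of the disconnections

12 ⇒ 11. The two phenolic O–H bonds are replaced by O–Si bonds. A free phenol para to a benzylic ether would not survive the bases, hydrides and Lewis acids used earlier. A silyl ether is removed by fluoride, which neither touches the benzylic C–O bonds (as hydrogenolysis would) nor needs acid. The forward step must keep the liberated phenol protonated.

11 ⇒ 10 ⇒ 9. No skeletal bond is cut; the C–H bonds at C4 and C8 are traced back through lactols to lactone carbonyls. The gain is that the carbonyls are what the dimerisation delivers and that they acidify C1–H and C5–H. The forward reduction has to pass through cyclic oxocarbenium ions, so that the ring oxygens stay in place, and must not ionise the benzylic C2–O3 and C6–O7 bonds.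

9 ⇒ 7. The C1–O and C5–O bonds are cut, because each bridgehead is α to one lactone carbonyl. This removes both tertiary alcohols and leads back to the dimerisation product. The forward oxidation must be faster than fragmentation of the enolate. It must also be done one bridgehead at a time, by way of 8: only while the neighbouring bridgehead is still sp3 does the cis ring fusion force the new oxygen to take the place of the hydrogen.

7 ⇒ 6 ⇒ 4 + 5. The acyl C–O bonds of both lactones are opened and the resulting amide C–N bonds are cut. The dimerisation cannot be made enantioselective, so the enantiomers of 4 must be turned into diastereomers. The lactone carbonyls are the only handles next to the stereocentres, and the auxiliary 5 ends up directly on the carbons attached to C1 and C5. The forward aminolysis must neither epimerise nor eliminate, and re-lactonisation must give back the same ring.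

4 ⇒ 3. The O–Si bonds are cut. The phenols are masked before any amine or base is used, and for that reason before the resolution and not after it, so that no phenoxide can expel the benzylic carboxylate.

3 ⇒ 2 ⇒ 1 + 1. The alkyl C–O bonds C2–O3 and C6–O7 are cut to reach 2, and C1–C5 is cut to reach two molecules of 1. This single operation removes both rings, three skeletal bonds and the relative configuration of four centres, and ends at one commercial C10 acid. The precursor must carry a free phenol (to be oxidised) and a free carboxylic acid (to close the rings), so no protecting or auxiliary group can be placed on it and 1 is used as bought. The forward step must favour 8–8 over 8–5 and 8–O–4 coupling, and the racemate has to be accepted.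

## Other disconnections considered

Alternative 1: The cut is made at C1–C8 and C5–C4, the bonds from the bridgeheads to the methylene carbons. C1, C5 and their oxygens then come from the tartrate-derived diketone acetonide A1, whose aryl ketone carbons are C2 and C6.
- Forward key step: A1 would be deprotonated at C1 with KN(SiMe3)2 and alkylated with BnOCH2Cl, and the same repeated at C5 in the same flask, to give the bis(benzyloxymethyl) diketone A2. Each electrophile has to enter cis to the neighbouring aroyl group, which amounts to retention at both dioxolane carbons.
- In its favour: the absolute configuration of C1 and C5 is bought from the chiral pool, so there is no resolution and no loss of half the material. Both tertiary C–O bonds exist from the start, so no enolate oxidation is needed. On these two points it is better than the chosen plan.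
- Against it here: the enolate of an α,β-dioxygenated ketone has a β-alkoxy leaving group in the acetal ring and can fragment. The second alkylation builds a second fully substituted carbon next to the first. The key step closes no ring and sets neither C2 nor C6.
- What would remain after A2: a ketone reduction that must set C2 and C6 under substrate control; a debenzylation next to electron-rich benzylic alcohols; a double cyclisation in which the crossed closure (C2–O–C4) competes with closure between the two hydroxymethyl groups (C4–O–C8); and removal of the acetal under acid.
- Comparison: on structure both plans fit the C2 symmetry equally well. On mechanism both depend on enolates that carry a β-leaving group, so they are equal in that risk. On step economy the chosen plan is shorter and forms three bonds and two rings in its key step, against two bonds and no ring here.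

Alternative 2: The cut is made at C2–O3 and C6–O7, and the C1 and C5 hydroxyls are traced back to epoxide oxygens. This leads to the (E,E)-dienediol A3, an 8–8 skeleton that a double Stobbe-type condensation and reduction would supply.
- Forward key step: Ti(OiPr)4, L-(+)-diethyl tartrate and tBuOOH would epoxidise both allylic alcohol units of A3 (Sharpless epoxidation). Each hydroxymethyl group would then open the benzylic epoxide carbon of the other half (5-endo, inversion), giving prinsepiol bis(allyl) ether A4, which needs only deallylation with Pd(PPh3)4.
- In its favour: all four stereocentres, both rings and four C–O bonds are formed in one operation. The configuration comes from a catalyst, and two independent enantioselective events on one molecule should raise the enantiomeric purity of the C2-symmetric product. The (E) geometry translates into the aryl group being cis to the adjacent hydroxyl. On absolute stereocontrol and on step economy it is clearly better than the chosen plan.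
- Against it: aryl epoxides with a para oxygen open easily by an SN1 path, which would loosen the link between alkene geometry and the configuration at C2/C6. Once the first oxolane has closed, the hydroxymethyl group of the second alkene has become a ring ether, so the second epoxidation must either outrun the first cyclisation or be directed by the new tertiary hydroxyl under substrate control. A benzylic cation next to a titanium alkoxide invites a semipinacol shift. The twisted 2,3-disubstituted diene may epoxidise slowly.
- Comparison: both plans use the same 8–8 bond, made there by carbonyl chemistry before the key step and here by radical coupling in it. The chosen plan relies on thermodynamically guided lactonisation and on ring strain for the hydroxylation, which depend less on the timing of events than this cascade. On step count the alternative wins.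

Alternative 3: The cut is made at the two aryl–carbon bonds at C2 and C6.
- Forward key step: the tartrate-derived bis(lactol acetate) A5 would be ionised by BF3·OEt2 or Me3SiBr to oxocarbenium ions at C2 and C6, and the diarylzinc A6 would deliver an aryl group to each. The product would be the fully silylated prinsepiol A7, from which fluoride removes all four silyl groups.
- In its favour: the route is convergent, the aryl groups enter last (better than the chosen plan for analogues), and the core carries the bridgehead oxygens and the absolute configuration from the chiral pool, so no resolution is needed. Arylation of cyclic oxocarbenium ions by diarylzinc reagents is an established reaction type. The convex face of the cis-fused bicycle is the open one, and an adjacent oxygen on a five-membered oxocarbenium ion commonly directs a nucleophile to the 1,2-cis position.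
- Against it: A5 itself needs the double hydroxymethylation of a tartrate enolate (the same hazard as in Alternative 1), followed by lactonisation, reduction, silylation and acetylation, so the sequence is long. Two arylations must both succeed on one molecule. The products are electron-rich benzylic ethers exposed to the same Lewis acid that formed them, so epimerisation or reopening is possible. The key step closes no ring.
- Comparison: it is equal to the chosen plan in late-stage Lewis acid risk, better in convergence and in the source of chirality, and worse in length and in the number of bonds made per step.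

Key step: step 1

Remark on the chemistry: 2, 3 and 4 are racemic and their SMILES show the enantiomer that leads to 12; 3 differs from 12 only by hydrogen for hydroxyl at C1 and C5 and by C=O for CH2 at C4 and C8, and the locants C1–C8 of the bicycle are used for open-chain compounds as well.

## Route

Step 1
Reactants: 1 (E)-ferulic acid (two molecules)
Product: 3 rac-(1S,2S,5S,6S)-2,6-bis(4-hydroxy-3-methoxyphenyl)-3,7-dioxabicyclo[3.3.0]octane-4,8-dione (cis-fused; each aryl group cis to the neighbouring bridgehead hydrogen), via bis(quinone methide) diacid 2 (not isolated)
Conditions: FeCl3·6H2O (1.1 equiv), acetone–H2O (1:9), 0.02 M, rt; precipitate collected and recrystallised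
Reagents that add atoms: none
Why: FeCl3 (trivalent iron) takes one electron from each phenol to give phenoxyl radicals whose spin is shared by the oxygen, the ring carbon ortho to it and the side-chain β-carbon, and two radicals join at their β-carbons (C1–C5) to give 2; the closest known reaction type is the biomimetic dehydrodimerisation of 4-hydroxycinnamic acids to furofuran bis-lactones. Ring 1 closes when the carboxyl group on C5 adds through oxygen to the methide carbon C2 of the other half, and ring 2 closes in the same way between the carboxyl group on C1 and C6; both closures are 5-exo-trig conjugate additions that restore the arenes. C1 and C5 are set in the radical coupling without control, but only the like (C2-symmetric) diastereomer of 2 can close both rings, because a bicyclo[3.3.0] bis-lactone must be cis-fused, while the unlike diastereomer is diverted to open-chain and aryltetralin products. C2 and C6 are set in the lactonisations: the carboxylate attacks the quinone methide face that leaves the aryl group on the convex face, cis to the adjacent bridgehead hydrogen, and the addition is reversible enough to settle on this less crowded isomer. The step needs 8–8 selectivity over 8–5 and 8–O–4 coupling; the free carboxylic acid (which traps the methide at once), high dilution in water and precipitation of 3 favour it, but only moderately. No enantiocontrol is possible, so 3 is racemic.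

Step 2
Reactants: 3 racemic bis-lactone
Product: 4 rac-(1S,2S,5S,6S)-2,6-bis[3-methoxy-4-(triisopropylsilyloxy)phenyl]-3,7-dioxabicyclo[3.3.0]octane-4,8-dione
Conditions: iPr3SiCl (2.5 equiv), imidazole (5 equiv), DMF, rt
Reagents that add atoms: triisopropylsilyl chloride, CC(C)[Si](Cl)(C(C)C)C(C)C
Why: Silylation of phenols with a silyl chloride and imidazole; the lactones and the benzylic C–O bonds are inert to this weak base. The bulky triisopropylsilyl ether is chosen because it has to pass AlMe3, hot dilute acid, KN(SiMe3)2, iBu2AlH and BF3·OEt2, and because a silyl ether, unlike a phenoxide, cannot expel the benzylic carboxylate as a quinone methide.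

Step 3
Reactants: 4 racemic bis-silyl bis-lactone; 5 (S)-1-phenylethylamine
Product: 6 (2S,3S)-2,3-bis{(S)-hydroxy[3-methoxy-4-(triisopropylsilyloxy)phenyl]methyl}-N1,N4-bis[(1S)-1-phenylethyl]butanediamide
Conditions: (S)-PhCH(Me)NH2 (5 equiv), AlMe3 (5 equiv), CH2Cl2, 0 °C → rt; the diastereomeric bis(hydroxy amide) formed from the other enantiomer of 4 is removed on SiO2 or by crystallisation
Reagents that add atoms: (S)-1-phenylethylamine (5), C[C@H](N)c1ccccc1
Why: AlMe3-mediated aminolysis of lactones: the dimethylaluminium amide of 5 opens both γ-lactones at the acyl carbon under non-basic conditions, so C1, C2, C5 and C6 are untouched and no new stereocentre is formed. The two enantiomers of 4 give two diastereomeric bis(hydroxy amides), in which the (S)-1-phenylethyl groups sit on the carbonyls next to C1 and C5, and 6 is the one derived from the (1S,2S,5S,6S) enantiomer; separating such hydroxy amides is the classical way of resolving lactones.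

Step 4
Reactants: 6 bis(hydroxy amide)
Product: 7 (1S,2S,5S,6S)-2,6-bis[3-methoxy-4-(triisopropylsilyloxy)phenyl]-3,7-dioxabicyclo[3.3.0]octane-4,8-dione (single enantiomer)
Conditions: 1 M H2SO4–dioxane (1:1), 80 °C; 5 recovered from the aqueous phase after basification
Reagents that add atoms: none
Why: Neighbouring-group-assisted cleavage of γ-hydroxy amides: under dilute acid each benzylic hydroxyl attacks the protonated amide in the 1,4-position and expels the ammonium ion (N→O acyl transfer), so both five-membered lactones re-form with the C–O bonds at C2 and C6 unbroken, hence with retention. Should a benzylic cation intervene, reclosure is expected to favour the cis-fused bicycle with the aryl groups on the less crowded convex face; aryl triisopropylsilyl ethers should tolerate hot dilute aqueous acid.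

Step 5
Reactants: 7 enantiopure bis-silyl bis-lactone
Product: 9 (1S,2R,5S,6R)-1,5-dihydroxy-2,6-bis[3-methoxy-4-(triisopropylsilyloxy)phenyl]-3,7-dioxabicyclo[3.3.0]octane-4,8-dione, via monohydroxy bis-lactone 8 (not isolated)
Conditions: KN(SiMe3)2 (1.1 equiv), THF, −78 °C, then 2-(phenylsulfonyl)-3-phenyloxaziridine (1.3 equiv); then KN(SiMe3)2 (1.3 equiv), −78 °C, then the oxaziridine (1.5 equiv), −78 → −50 °C; AcOH
Reagents that add atoms: 2-(phenylsulfonyl)-3-phenyloxaziridine, O=S(=O)(N1OC1c1ccccc1)c1ccccc1
Why: Enolate oxidation with an N-sulfonyloxaziridine (Davis oxidation), done one bridgehead at a time: KN(SiMe3)2 removes the C1–H α to the C8 carbonyl, and oxygen can only be delivered cis to the still sp3 C5–H because a trans-fused bicyclo[3.3.0]octane is prohibitively strained, so OH replaces H with retention to give 8; loss of the ring carboxylate from C2 would be the reverse of a 5-endo-trig closure, for which the enolate π-system is poorly aligned with the C2–O3 bond. The second deprotonation at C5 gives a β-oxido enolate of the Fráter–Seebach type, in which the alkoxide is no leaving group, and oxidation must again occur cis to the C1 oxygen; this gives the cis-diol 9 with each hydroxyl cis to the neighbouring aryl group. The potassium counter-ion keeps the enolates from adding to the sulfonylimine by-product.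

Step 6
Reactants: 9 dihydroxy bis-lactone
Product: 10 (1S,2R,5S,6R)-2,6-bis[3-methoxy-4-(triisopropylsilyloxy)phenyl]-3,7-dioxabicyclo[3.3.0]octane-1,4,5,8-tetrol (bis-lactol; mixture of anomers at C4 and C8)
Conditions: iBu2AlH (6 equiv), CH2Cl2, −78 °C; aq. potassium sodium tartrate
Reagents that add atoms: none
Why: Partial reduction of γ-lactones to lactols with iBu2AlH at low temperature; the aluminium hemiacetals, held additionally by the neighbouring aluminium alkoxides of the tertiary hydroxyls, persist at −78 °C and collapse to the lactols only on work-up, so over-reduction to the open diol is avoided. The new centres C4 and C8 form as anomeric mixtures, which is of no consequence because they become CH2 in step 7; silyl and benzylic ethers are inert.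

Step 7
Reactants: 10 bis-lactol
Product: 11 (1S,2R,5S,6R)-2,6-bis[3-methoxy-4-(triisopropylsilyloxy)phenyl]-3,7-dioxabicyclo[3.3.0]octane-1,5-diol (prinsepiol bis(triisopropylsilyl) ether)
Conditions: Et3SiH (10 equiv), BF3·OEt2 (4 equiv), CH2Cl2, −78 → −30 °C; aq. NaHCO3
Reagents that add atoms: none
Why: Ionic hydrogenation of lactols: BF3·OEt2 ionises each hemiacetal to a cyclic oxocarbenium ion (O3=C4, O7=C8), which Et3SiH reduces, so the ring oxygens and the C2–O3 and C6–O7 bonds from the key step are never broken and C1, C2, C5 and C6 keep their configuration. Low temperature confines ionisation to the hemiacetal carbons; the benzylic ethers are flanked by electron-withdrawing tertiary carbinols and carry silyloxyaryl groups that donate far less than a phenoxide, and the tertiary alcohols need no protection.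

Step 8
Reactants: 11 bis-silyl ether
Product: 12 prinsepiol, (1S,2R,5S,6R)-2,6-bis(4-hydroxy-3-methoxyphenyl)-3,7-dioxabicyclo[3.3.0]octane-1,5-diol
Conditions: Bu4NF (2.4 equiv), AcOH (2.4 equiv), THF, 0 °C
Reagents that add atoms: none
Why: Fluoride cleavage of aryl silyl ethers; buffering with acetic acid keeps the liberated phenols protonated, so no phenoxide can open the benzylic ethers by way of a quinone methide. No stereocentre is involved and nothing else in the molecule reacts with fluoride.

## Compound list

1 | (E)-ferulic acid, (E)-3-(4-hydroxy-3-methoxyphenyl)prop-2-enoic acid | COc1cc(/C=C/C(=O)O)ccc1O | starting material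
2 | rac-(2R,3R)-2,3-bis[(3-methoxy-4-oxocyclohexa-2,5-dien-1-ylidene)methyl]butanedioic acid (like diastereomer; bis(quinone methide) diacid) | OC(=O)[C@H](C=C1C=CC(=O)C(OC)=C1)[C@@H](C=C2C=CC(=O)C(OC)=C2)C(=O)O | intermediate
3 | rac-(1S,2S,5S,6S)-2,6-bis(4-hydroxy-3-methoxyphenyl)-3,7-dioxabicyclo[3.3.0]octane-4,8-dione | COc1cc([C@H]2OC(=O)[C@@H]3[C@@H](c4ccc(O)c(OC)c4)OC(=O)[C@H]23)ccc1O | intermediate
4 | rac-(1S,2S,5S,6S)-2,6-bis[3-methoxy-4-(triisopropylsilyloxy)phenyl]-3,7-dioxabicyclo[3.3.0]octane-4,8-dione | COc1cc([C@H]2OC(=O)[C@@H]3[C@@H](c4ccc(O[Si](C(C)C)(C(C)C)C(C)C)c(OC)c4)OC(=O)[C@H]23)ccc1O[Si](C(C)C)(C(C)C)C(C)C | intermediate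
5 | (S)-1-phenylethylamine | C[C@H](N)c1ccccc1 | starting material
6 | (2S,3S)-2,3-bis{(S)-hydroxy[3-methoxy-4-(triisopropylsilyloxy)phenyl]methyl}-N1,N4-bis[(1S)-1-phenylethyl]butanediamide | COc1cc([C@@H](O)[C@@H](C(=O)N[C@@H](C)c2ccccc2)[C@H](C(=O)N[C@@H](C)c3ccccc3)[C@H](O)c4ccc(O[Si](C(C)C)(C(C)C)C(C)C)c(OC)c4)ccc1O[Si](C(C)C)(C(C)C)C(C)C | intermediate
7 | (1S,2S,5S,6S)-2,6-bis[3-methoxy-4-(triisopropylsilyloxy)phenyl]-3,7-dioxabicyclo[3.3.0]octane-4,8-dione (single enantiomer) | COc1cc([C@H]2OC(=O)[C@@H]3[C@@H](c4ccc(O[Si](C(C)C)(C(C)C)C(C)C)c(OC)c4)OC(=O)[C@H]23)ccc1O[Si](C(C)C)(C(C)C)C(C)C | intermediate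
8 | (1R,2R,5R,6S)-1-hydroxy-2,6-bis[3-methoxy-4-(triisopropylsilyloxy)phenyl]-3,7-dioxabicyclo[3.3.0]octane-4,8-dione (OH in place of the C1 hydrogen of 7, retention) | COc1cc([C@H]2OC(=O)[C@@H]3[C@@H](c4ccc(O[Si](C(C)C)(C(C)C)C(C)C)c(OC)c4)OC(=O)[C@]23O)ccc1O[Si](C(C)C)(C(C)C)C(C)C | intermediate
9 | (1S,2R,5S,6R)-1,5-dihydroxy-2,6-bis[3-methoxy-4-(triisopropylsilyloxy)phenyl]-3,7-dioxabicyclo[3.3.0]octane-4,8-dione | COc1cc([C@H]2OC(=O)[C@]3(O)[C@@H](c4ccc(O[Si](C(C)C)(C(C)C)C(C)C)c(OC)c4)OC(=O)[C@]23O)ccc1O[Si](C(C)C)(C(C)C)C(C)C | intermediate
10 | (1S,2R,5S,6R)-2,6-bis[3-methoxy-4-(triisopropylsilyloxy)phenyl]-3,7-dioxabicyclo[3.3.0]octane-1,4,5,8-tetrol (anomers at C4 and C8) | COc1cc([C@H]2OC(O)[C@]3(O)[C@@H](c4ccc(O[Si](C(C)C)(C(C)C)C(C)C)c(OC)c4)OC(O)[C@]23O)ccc1O[Si](C(C)C)(C(C)C)C(C)C | intermediate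
11 | (1S,2R,5S,6R)-2,6-bis[3-methoxy-4-(triisopropylsilyloxy)phenyl]-3,7-dioxabicyclo[3.3.0]octane-1,5-diol | COc1cc([C@H]2OC[C@]3(O)[C@@H](c4ccc(O[Si](C(C)C)(C(C)C)C(C)C)c(OC)c4)OC[C@]23O)ccc1O[Si](C(C)C)(C(C)C)C(C)C | intermediate
12 | prinsepiol, (1S,2R,5S,6R)-2,6-bis(4-hydroxy-3-methoxyphenyl)-3,7-dioxabicyclo[3.3.0]octane-1,5-diol | COc1cc([C@H]2OC[C@]3(O)[C@@H](c4ccc(O)c(OC)c4)OC[C@]23O)ccc1O | target

## Step count and least certain steps

Total step count: 8. Longest linear sequence: 8 steps (1 → 12).

**Step 1 (key step).**
- Most likely to go wrong: coupling of the phenoxyl radicals through the ring carbon ortho to oxygen or through oxygen (8–5, 8–O–4) instead of β–β; failure of the unlike β–β adduct to lactonise twice; further oxidation of the phenolic product to oligomers. All of these follow from the fact that radical coupling obeys spin density and not a directing group.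
- Fallback (sets out from 1, returns at 3): the C1–C5 bond is made by two-electron enolate chemistry and the benzylic C–O bonds by a separate oxidation. Hydrogenation of 1 (H2, Pd/C, EtOAc) gives 3-(4-hydroxy-3-methoxyphenyl)propanoic acid F1. Silylation of both acidic groups (iPr3SiCl, imidazole, DMF) gives the silyl ether silyl ester F2, and AcOH–THF–H2O at rt hydrolyses the silyl ester alone to give the silyl ether acid F3. The dianion of F3 (LiN(iPr)2, 2.2 equiv, THF, −78 °C) is coupled at the α-carbons with I2 (0.5 equiv) to give the 2,3-bis(arylmethyl)succinic acid F4, whose like (racemic) diastereomer is separated from the meso form by crystallisation. Bu4NF frees the phenols to give the diacid F5. DDQ (2.2 equiv, dioxane, rt) dehydrogenates each 4-alkylphenol unit to its quinone methide, which is 2, and lactonisation as in step 1 gives 3. The position of the C–C bond is then fixed by the enolate and not by spin density.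

**Step 3 (with the re-lactonisation of step 4).**
- Most likely to go wrong: incomplete opening of the second lactone; imide formation between the first amide and the neighbouring lactone carbonyl; elimination of the benzylic carboxylate under the amide base; poor discrimination of 6 from its diastereomer on silica or in crystallisation; partial loss of the silyl ethers or epimerisation at the benzylic carbons in the hot acid of step 4.
- Fallback (sets out from 4, returns at 7): racemic 4 is separated directly into its enantiomers by preparative chromatography on a chiral stationary phase (cellulose or amylose tris(3,5-dimethylphenylcarbamate)). This replaces covalent derivatisation by a physical separation, makes no new compound and removes steps 3 and 4.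

**Step 5.**
- Most likely to go wrong: ring-opening elimination of the bridgehead enolate by loss of the β-carboxylate at C2 or C6; retro-aldol cleavage of the C1–C5 bond in the β-oxido lactone formed after the first oxidation; incomplete formation of the second enolate next to the alkoxide; addition of an enolate to the sulfonylimine; loss of stereocontrol if both bridgeheads are enolised at the same time, because the ring fusion then no longer dictates the face.
- Fallback (sets out from 7, returns at 9): two Rubottom oxidations in which the enolate exists only fleetingly and no free β-alkoxide is formed. 7 is treated with LiN(iPr)2 in the presence of Me3SiCl (THF, −78 °C) to give the mono(trimethylsilyl ketene acetal) F6. Dimethyldioxirane (acetone, −78 °C) epoxidises F6 cis to the C5 hydrogen, and silyl migration gives the silylated monohydroxy bis-lactone F7 (the 1-O-trimethylsilyl ether of 8). The same two operations on F7 give the ketene acetal F8 and then the bis(trimethylsilyloxy) bis-lactone F9 (the 1,5-bis-O-trimethylsilyl ether of 9). AcOH–THF–H2O removes the two trimethylsilyl groups and gives 9.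

**Step 7.**
- Most likely to go wrong: ionisation of the benzylic C2–O3 or C6–O7 bonds by BF3·OEt2, followed either by hydride capture (reductive ring opening) or by epimerisation at C2/C6; stalling at a half-reduced lactol.
- Fallback (sets out from 9, returns at 12): reduction to the open chain and acid-mediated ring closure at the benzylic carbons. LiAlH4 (THF, 0 °C) reduces both lactones of 9 to the silylated hexaol F10. Bu4NF frees the phenols to give the hexaol F11. A catalytic amount of 10-camphorsulfonic acid (THF–CH2Cl2, rt) ionises each 4-hydroxybenzylic alcohol, and the primary hydroxyl of the other half closes the oxolane (C2–O3, C6–O7). The aryl groups should settle on the convex face under thermodynamic control, which gives 12 directly. Neither a tertiary hydroxyl nor the hydroxymethyl group on the adjacent carbon can reach the benzylic cation through a five-membered ring, so only the crossed closure is open.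

## Further compounds

F1 | step 1 | 3-(4-hydroxy-3-methoxyphenyl)propanoic acid | COc1cc(CCC(=O)O)ccc1O
F2 | step 1 | triisopropylsilyl 3-[3-methoxy-4-(triisopropylsilyloxy)phenyl]propanoate | COc1cc(CCC(=O)O[Si](C(C)C)(C(C)C)C(C)C)ccc1O[Si](C(C)C)(C(C)C)C(C)C
F3 | step 1 | 3-[3-methoxy-4-(triisopropylsilyloxy)phenyl]propanoic acid | COc1cc(CCC(=O)O)ccc1O[Si](C(C)C)(C(C)C)C(C)C
F4 | step 1 | rac-(2R,3R)-2,3-bis[3-methoxy-4-(triisopropylsilyloxy)benzyl]butanedioic acid | COc1cc(C[C@@H](C(=O)O)[C@@H](Cc2ccc(O[Si](C(C)C)(C(C)C)C(C)C)c(OC)c2)C(=O)O)ccc1O[Si](C(C)C)(C(C)C)C(C)C
F5 | step 1 | rac-(2R,3R)-2,3-bis(4-hydroxy-3-methoxybenzyl)butanedioic acid | COc1cc(C[C@@H](C(=O)O)[C@@H](Cc2ccc(O)c(OC)c2)C(=O)O)ccc1O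
F0 | step 3 | none | none
F6 | step 5 | mono(trimethylsilyl ketene acetal) of 7 (C1=C8 enol ether; C2, C5, C6 as in 7) | COc1cc([C@H]2OC(=O)[C@@H]3[C@@H](c4ccc(O[Si](C(C)C)(C(C)C)C(C)C)c(OC)c4)OC(O[Si](C)(C)C)=C23)ccc1O[Si](C(C)C)(C(C)C)C(C)C
F7 | step 5 | 1-O-trimethylsilyl ether of 8 | COc1cc([C@H]2OC(=O)[C@@H]3[C@@H](c4ccc(O[Si](C(C)C)(C(C)C)C(C)C)c(OC)c4)OC(=O)[C@]23O[Si](C)(C)C)ccc1O[Si](C(C)C)(C(C)C)C(C)C
F8 | step 5 | trimethylsilyl ketene acetal of F7 (C5=C4 enol ether) | COc1cc([C@H]2OC(O[Si](C)(C)C)=C3[C@@H](c4ccc(O[Si](C(C)C)(C(C)C)C(C)C)c(OC)c4)OC(=O)[C@]23O[Si](C)(C)C)ccc1O[Si](C(C)C)(C(C)C)C(C)C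
F9 | step 5 | 1,5-bis-O-trimethylsilyl ether of 9 | COc1cc([C@H]2OC(=O)[C@]3(O[Si](C)(C)C)[C@@H](c4ccc(O[Si](C(C)C)(C(C)C)C(C)C)c(OC)c4)OC(=O)[C@]23O[Si](C)(C)C)ccc1O[Si](C(C)C)(C(C)C)C(C)C
F10 | step 7 | (1R,2S,3S,4R)-2,3-bis(hydroxymethyl)-1,4-bis[3-methoxy-4-(triisopropylsilyloxy)phenyl]butane-1,2,3,4-tetrol | COc1cc([C@@H](O)[C@@](O)(CO)[C@](O)(CO)[C@H](O)c2ccc(O[Si](C(C)C)(C(C)C)C(C)C)c(OC)c2)ccc1O[Si](C(C)C)(C(C)C)C(C)C
F11 | step 7 | (1R,2S,3S,4R)-1,4-bis(4-hydroxy-3-methoxyphenyl)-2,3-bis(hydroxymethyl)butane-1,2,3,4-tetrol | COc1cc([C@@H](O)[C@@](O)(CO)[C@](O)(CO)[C@H](O)c2ccc(O)c(OC)c2)ccc1O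
A1 | alternative 1 | (4R,5R)-4,5-bis[4-(tert-butyldimethylsilyloxy)-3-methoxybenzoyl]-2,2-dimethyl-1,3-dioxolane | O=C(c1ccc(O[Si](C)(C)C(C)(C)C)c(OC)c1)[C@@H]2OC(C)(C)O[C@H]2C(=O)c3ccc(O[Si](C)(C)C(C)(C)C)c(OC)c3
A2 | alternative 1 | C2-symmetric 4,5-bis(benzyloxymethyl) derivative of A1 | O=C(c1ccc(O[Si](C)(C)C(C)(C)C)c(OC)c1)[C@]2(COCc3ccccc3)OC(C)(C)O[C@@]2(COCc4ccccc4)C(=O)c5ccc(O[Si](C)(C)C(C)(C)C)c(OC)c5
A3 | alternative 2 | (2E,3E)-2,3-bis[(4-allyloxy-3-methoxyphenyl)methylidene]butane-1,4-diol | OC/C(=C/c1ccc(OCC=C)c(OC)c1)/C(CO)=C\c2ccc(OCC=C)c(OC)c2
A4 | alternative 2 | prinsepiol 4′,4″-bis(allyl) ether | COc1cc([C@H]2OC[C@]3(O)[C@@H](c4ccc(OCC=C)c(OC)c4)OC[C@]23O)ccc1OCC=C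
A5 | alternative 3 | cis-fused 1,5-bis(trimethylsilyloxy)-3,7-dioxabicyclo[3.3.0]octane-2,6-diyl diacetate (anomers at C2 and C6) | CC(=O)OC1OC[C@]2(O[Si](C)(C)C)C(OC(C)=O)OC[C@]12O[Si](C)(C)C
A6 | alternative 3 | bis[4-(tert-butyldimethylsilyloxy)-3-methoxyphenyl]zinc | COc1cc([Zn]c2ccc(O[Si](C)(C)C(C)(C)C)c(OC)c2)ccc1O[Si](C)(C)C(C)(C)C
A7 | alternative 3 | prinsepiol 1,5-bis(trimethylsilyl) 4′,4″-bis(tert-butyldimethylsilyl) ether | COc1cc([C@H]2OC[C@]3(O[Si](C)(C)C)[C@@H](c4ccc(O[Si](C)(C)C(C)(C)C)c(OC)c4)OC[C@]23O[Si](C)(C)C)ccc1O[Si](C)(C)C(C)(C)C
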